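**Retrosynthetic overview**
- The tetronic acid ring is closed last, by Lacey–Dieckmann cyclisation of the O‑propanoyl α‑hydroxy methyl ester that carries the whole side chain.
- That hydroxy ester comes from forming the C5–C6 bond under blue light: an Ir/Ni ring‑opening decarboxylative allylation joins a trans δ‑lactone (as its carboxylate) to a furyl‑geranyl allylic benzoate.
- The trans δ‑lactone comes from Me2CuLi anti‑addition to an (R)‑dihydropyranone, made by RCM of the acrylate of methyl (R)‑2‑hydroxypent‑4‑enoate, itself from methyl (R)‑glycidate. This bought centre becomes ring C5 and directs the chain methyl centre.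
- The allylic benzoate comes from Cu‑catalysed sp3–sp3 coupling of 2‑(3‑furyl)ethyl Grignard with (2E,6E)‑8‑bromogeranyl benzoate, made by SeO2 oxidation of geranyl benzoate (both E‑olefins bought).
- Ring order: temporary δ‑lactone (step 3), opened in step 9, then the tetronic acid (step 11); the furan is bought intact.

Assumption: methyl (R)‑glycidate (made commercially from L‑serine), geranyl benzoate and 2‑(furan‑3‑yl)ethan‑1‑ol are taken as catalogue compounds.

**Step 1**
Reactants: 1 methyl (2R)-oxirane-2-carboxylate (methyl (R)-glycidate)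
Product: 2 methyl (2R)-2-hydroxypent-4-enoate
Conditions: CH2=CHMgBr (1.2 equiv), CuI (10 mol %), THF, −60 to −30 °C; aq. NH4Cl
Reagents that add atoms: vinylmagnesium bromide, C=C[Mg]Br
Why: Copper‑catalysed Grignard opening of the glycidic ester at the unsubstituted C3 (SN2 epoxide opening) is faster than ester attack at low temperature and leaves the bought C2–O centre untouched, so (R) is carried over.

**Step 2**
Reactants: 2 methyl (2R)-2-hydroxypent-4-enoate
Product: 3 methyl (2R)-2-(prop-2-enoyloxy)pent-4-enoate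
Conditions: CH2=CHCOCl (1.2 equiv), Et3N (1.5 equiv), DMAP (5 mol %), CH2Cl2, 0 °C
Reagents that add atoms: acryloyl chloride, C=CC(=O)Cl
Why: DMAP‑catalysed O‑acylation of the secondary alcohol; no bond to the stereocentre is broken.

**Step 3**
Reactants: 3 methyl (2R)-2-(prop-2-enoyloxy)pent-4-enoate
Product: 4 methyl (2R)-6-oxo-3,6-dihydro-2H-pyran-2-carboxylate
Conditions: RuCl2(=CHPh)(H2IMes)(PCy3) (second-generation Grubbs catalyst, 3 mol %), CH2Cl2 (5 mM), 40 °C
Reagents that add atoms: none
Why: Ring‑closing olefin metathesis of the acrylate/allyl diene gives the six‑membered α,β‑unsaturated lactone, driven by loss of ethene; the stereocentre is not involved.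

**Step 4**
Reactants: 4 methyl (2R)-6-oxo-3,6-dihydro-2H-pyran-2-carboxylate
Product: 5 methyl (2R,4S)-4-methyl-6-oxooxane-2-carboxylate (trans)
Conditions: Me2CuLi (1.5 equiv, from MeLi and CuI), Et2O, −78 °C, 30 min; aq. NH4Cl at −78 °C
Reagents that add atoms: lithium dimethylcuprate, [Li+].C[Cu-]C
Why: Organocuprate 1,4‑addition; methyl enters axially on the half‑chair face anti to the pseudo‑equatorial C2 ester (trans selectivity established for 6‑substituted 5,6‑dihydropyran‑2‑ones), so the bought C2 centre sets C4 as (S), and the cold, weakly basic cuprate avoids γ‑deprotonation and ring opening.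

**Step 5**
Reactants: 6 2-(furan-3-yl)ethan-1-ol
Product: 7 3-(2-bromoethyl)furan
Conditions: CBr4 (1.2 equiv), PPh3 (1.25 equiv), CH2Cl2, 0 °C
Reagents that add atoms: carbon tetrabromide, BrC(Br)(Br)Br
Why: Appel bromination of the primary alcohol under neutral conditions that the acid‑sensitive furan tolerates.

**Step 6**
Reactants: 8 (2E)-3,7-dimethylocta-2,6-dien-1-yl benzoate (geranyl benzoate)
Product: 9 (2E,6E)-8-hydroxy-3,7-dimethylocta-2,6-dien-1-yl benzoate
Conditions: SeO2 (0.3 equiv), t-BuOOH (2.5 equiv), salicylic acid (10 mol %), CH2Cl2, 23 °C, stopped at about 60 % conversion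
Reagents that add atoms: tert-butyl hydroperoxide, CC(C)(C)OO (oxygen relayed through SeO2, O=[Se]=O)
Why: Sharpless–Umbreit catalytic SeO2 allylic oxidation (ene reaction then 2,3‑sigmatropic shift) hydroxylates the E‑methyl of the terminal, electron‑richer olefin; the 2,3‑olefin is deactivated by the allylic benzoate.

**Step 7**
Reactants: 9 (2E,6E)-8-hydroxy-3,7-dimethylocta-2,6-dien-1-yl benzoate
Product: 10 (2E,6E)-8-bromo-3,7-dimethylocta-2,6-dien-1-yl benzoate
Conditions: CBr4 (1.2 equiv), PPh3 (1.25 equiv), CH2Cl2, −20 °C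
Reagents that add atoms: carbon tetrabromide, BrC(Br)(Br)Br
Why: Appel bromination of a primary allylic alcohol proceeds without allylic transposition and keeps the 6E geometry.

**Step 8**
Reactants: 7 3-(2-bromoethyl)furan; 10 (2E,6E)-8-bromo-3,7-dimethylocta-2,6-dien-1-yl benzoate
Product: 12 (2E,6E)-10-(furan-3-yl)-3,7-dimethyldeca-2,6-dien-1-yl benzoate, via furylethyl Grignard reagent 11 (not isolated)
Conditions: 7, Mg turnings, THF, 35 °C; then added slowly to 10 and Li2CuCl4 (3 mol %), THF, −78 to −20 °C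
Reagents that add atoms: none
Why: Kochi–Schlosser copper‑catalysed Grignard coupling displaces the primary allylic bromide by SN2 (γ‑attack would build a quaternary carbon), so the 6E olefin is kept, and the benzoate survives at −20 °C or below.

**Step 9**
Reactants: 5 methyl (2R,4S)-4-methyl-6-oxooxane-2-carboxylate; 12 (2E,6E)-10-(furan-3-yl)-3,7-dimethyldeca-2,6-dien-1-yl benzoate
Product: 14 methyl (2R,4R,7E,11E)-15-(furan-3-yl)-2-hydroxy-4,8,12-trimethylpentadeca-7,11-dienoate, via caesium hydroxy-carboxylate 13 (not isolated)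
Conditions: CsOH·H2O (1.0 equiv), MeCN/H2O 9:1, 0 °C, 30 min; then 12 (1.2 equiv), [Ir(dF(CF3)ppy)2(dtbbpy)]PF6 (1 mol %), NiCl2·glyme (10 mol %), dtbbpy (12 mol %), degassed, 450 nm LEDs, 25 °C; dilute HCl wash
Reagents that add atoms: none
Why: Proposed new method: ring‑opening decarboxylative allylation of a lactone by Ir/Ni dual photoredox catalysis — hydroxide opens the δ‑lactone much faster than it attacks the methyl ester to give carboxylate 13, the photoexcited trivalent iridium complex (about +1.2 V vs SCE) oxidises 13, loss of CO2 gives the primary C5 radical, zerovalent nickel–dtbbpy ionises benzoate 12 to a syn‑allylnickel species in the divalent state, radical capture gives a trivalent alkyl(allyl)nickel that reductively eliminates at the unsubstituted CH2 terminus (linear product, 7E kept because syn/anti exchange would need an η1 tertiary nickel alkyl), and the reduced iridium returns nickel to the zerovalent state; benzoate is a leaving group that is hard to oxidise, C4 is only adjacent to the radical carbon and C2 is remote so neither stereocentre can invert, and the closest known reaction types are Ir/Ni decarboxylative C(sp3)–C(sp3) coupling of carboxylic acids with alkyl halides and nickel‑catalysed reductive allylation of alkyl halides with allylic esters.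

**Step 10**
Reactants: 14 methyl (2R,4R,7E,11E)-15-(furan-3-yl)-2-hydroxy-4,8,12-trimethylpentadeca-7,11-dienoate
Product: 15 methyl (2R,4R,7E,11E)-15-(furan-3-yl)-4,8,12-trimethyl-2-(propanoyloxy)pentadeca-7,11-dienoate
Conditions: (EtCO)2O (1.5 equiv), Et3N (2 equiv), DMAP (10 mol %), CH2Cl2, 0 to 23 °C
Reagents that add atoms: propanoic anhydride, CCC(=O)OC(=O)CC
Why: DMAP‑catalysed acylation of the α‑hydroxy ester under conditions too mild to epimerise C2.

**Step 11**
Reactants: 15 methyl (2R,4R,7E,11E)-15-(furan-3-yl)-4,8,12-trimethyl-2-(propanoyloxy)pentadeca-7,11-dienoate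
Product: 16 (5R)-5-[(2R,5E,9E)-13-(furan-3-yl)-2,6,10-trimethyltrideca-5,9-dien-1-yl]-4-hydroxy-3-methylfuran-2(5H)-one (target)
Conditions: LiN(SiMe3)2 (3.0 equiv), THF, −78 to 0 °C; then cold 0.5 M HCl to pH 3
Reagents that add atoms: none
Why: Lacey–Dieckmann cyclisation: the propanoate enolate attacks the neighbouring methyl ester (5‑exo) and the tetronate forms irreversibly; at low temperature the C5 configuration of α‑acyloxy esters is retained, so ring C5 (R, from step 1) and chain C2 (R, from step 4) reach the target unchanged.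

**Compound list**
1 | methyl (2R)-oxirane-2-carboxylate | COC(=O)[C@H]1CO1 | starting material
2 | methyl (2R)-2-hydroxypent-4-enoate | COC(=O)[C@@H](CC=C)O | intermediate
3 | methyl (2R)-2-(prop-2-enoyloxy)pent-4-enoate | COC(=O)[C@@H](CC=C)OC(=O)C=C | intermediate
4 | methyl (2R)-6-oxo-3,6-dihydro-2H-pyran-2-carboxylate | COC(=O)[C@H]1CC=CC(=O)O1 | intermediate
5 | methyl (2R,4S)-4-methyl-6-oxooxane-2-carboxylate | COC(=O)[C@H]1C[C@H](C)CC(=O)O1 | intermediate
6 | 2-(furan-3-yl)ethan-1-ol | OCCc1ccoc1 | starting material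
7 | 3-(2-bromoethyl)furan | BrCCc1ccoc1 | intermediate
8 | (2E)-3,7-dimethylocta-2,6-dien-1-yl benzoate | O=C(OC/C=C(\C)CCC=C(C)C)c1ccccc1 | starting material
9 | (2E,6E)-8-hydroxy-3,7-dimethylocta-2,6-dien-1-yl benzoate | O=C(OC/C=C(\C)CC/C=C(\C)CO)c1ccccc1 | intermediate
10 | (2E,6E)-8-bromo-3,7-dimethylocta-2,6-dien-1-yl benzoate | O=C(OC/C=C(\C)CC/C=C(\C)CBr)c1ccccc1 | intermediate
11 | [2-(furan-3-yl)ethyl]magnesium bromide (furylethyl Grignard reagent) | Br[Mg]CCc1ccoc1 | intermediate (not isolated)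
12 | (2E,6E)-10-(furan-3-yl)-3,7-dimethyldeca-2,6-dien-1-yl benzoate | O=C(OC/C=C(\C)CC/C=C(\C)CCCc1ccoc1)c1ccccc1 | intermediate
13 | caesium (3S,5R)-5-hydroxy-6-methoxy-3-methyl-6-oxohexanoate (caesium hydroxy-carboxylate) | COC(=O)[C@@H](C[C@H](C)CC(=O)[O-])O.[Cs+] | intermediate (not isolated)
14 | methyl (2R,4R,7E,11E)-15-(furan-3-yl)-2-hydroxy-4,8,12-trimethylpentadeca-7,11-dienoate | COC(=O)[C@@H](C[C@H](C)CC/C=C(\C)CC/C=C(\C)CCCc1ccoc1)O | intermediate
15 | methyl (2R,4R,7E,11E)-15-(furan-3-yl)-4,8,12-trimethyl-2-(propanoyloxy)pentadeca-7,11-dienoate | COC(=O)[C@@H](C[C@H](C)CC/C=C(\C)CC/C=C(\C)CCCc1ccoc1)OC(=O)CC | intermediate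
16 | (5R)-5-[(2R,5E,9E)-13-(furan-3-yl)-2,6,10-trimethyltrideca-5,9-dien-1-yl]-4-hydroxy-3-methylfuran-2(5H)-one | CC1=C(O)[C@@H](C[C@H](C)CC/C=C(\C)CC/C=C(\C)CCCc2ccoc2)OC1=O | target

**Step count**
Total: 11 steps. Longest linear sequence: 7 steps (steps 1, 2, 3, 4, 9, 10, 11).

**Steps most likely to fail**

Step 9 (the new step). The risks are incomplete selectivity of hydroxide for the lactone over the methyl ester, slow oxidation of the unactivated carboxylate, and loss of linear or E selectivity at nickel. The fallback uses known chemistry, sets out from 5 and comes back at 14. Lactone 5 is opened with CsOH to 13 and bis‑silylated (TBSCl, imidazole, DMF) to tert-butyldimethylsilyl (3S,5R)-5-[(tert-butyldimethylsilyl)oxy]-6-methoxy-3-methyl-6-oxohexanoate F1. K2CO3 in aqueous MeOH cleaves only the silyl ester to give (3S,5R)-5-[(tert-butyldimethylsilyl)oxy]-6-methoxy-3-methyl-6-oxohexanoic acid F2. Suárez iododecarboxylation (PhI(OAc)2, I2, visible light, DCE) gives methyl (2R,4S)-2-[(tert-butyldimethylsilyl)oxy]-5-iodo-4-methylpentanoate F3. Nickel‑catalysed reductive cross‑electrophile allylation of F3 with 12 (NiCl2·glyme, terpyridine ligand, Zn, DMA, 25 °C, no light) gives methyl (2R,4R,7E,11E)-2-[(tert-butyldimethylsilyl)oxy]-15-(furan-3-yl)-4,8,12-trimethylpentadeca-7,11-dienoate F4. Bu4NF buffered with AcOH removes the silyl group and returns 14.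

Step 6. SeO2 oxidations of this kind stall at moderate conversion and over‑oxidise to the enal. The fallback sets out from 8 and comes back at 10. mCPBA (1.0 equiv, CH2Cl2, 0 °C) epoxidises the electron‑richer 6,7‑olefin to (2E)-5-(3,3-dimethyloxiran-2-yl)-3-methylpent-2-en-1-yl benzoate F5. TMSOTf/2,6‑lutidine then DBU isomerises the epoxide to (2E)-3,7-dimethyl-6-[(trimethylsilyl)oxy]octa-2,7-dien-1-yl benzoate F6. Citric acid in MeOH gives (2E)-6-hydroxy-3,7-dimethylocta-2,7-dien-1-yl benzoate F7. PBr3 (Et2O, −10 °C) brominates with allylic transposition (SN2′) to the (6E) primary bromide 10.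

Step 8. The Grignard reagent may attack the benzoate or give some γ‑substitution. The fallback sets out from 10 and comes back at 12. The dianion of bought 3‑(furan‑3‑yl)propanoic acid (LiN(iPr)2, 2.1 equiv, THF, −78 °C) is alkylated by 10 (SN2) to give 2-[(2E,6E)-8-(benzoyloxy)-2,6-dimethylocta-2,6-dien-1-yl]-3-(furan-3-yl)propanoic acid F8. DCC and 2‑mercaptopyridine N‑oxide give the Barton ester 2-thioxopyridin-1(2H)-yl 2-[(2E,6E)-8-(benzoyloxy)-2,6-dimethylocta-2,6-dien-1-yl]-3-(furan-3-yl)propanoate F9. Photolysis with t‑BuSH (Barton reductive decarboxylation) removes the extra carboxyl carbon and returns 12.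

**Further compounds**
F1 | step 9 | tert-butyldimethylsilyl (3S,5R)-5-[(tert-butyldimethylsilyl)oxy]-6-methoxy-3-methyl-6-oxohexanoate | COC(=O)[C@@H](C[C@H](C)CC(=O)O[Si](C)(C)C(C)(C)C)O[Si](C)(C)C(C)(C)C
F2 | step 9 | (3S,5R)-5-[(tert-butyldimethylsilyl)oxy]-6-methoxy-3-methyl-6-oxohexanoic acid | COC(=O)[C@@H](C[C@H](C)CC(=O)O)O[Si](C)(C)C(C)(C)C
F3 | step 9 | methyl (2R,4S)-2-[(tert-butyldimethylsilyl)oxy]-5-iodo-4-methylpentanoate | COC(=O)[C@@H](C[C@H](C)CI)O[Si](C)(C)C(C)(C)C
F4 | step 9 | methyl (2R,4R,7E,11E)-2-[(tert-butyldimethylsilyl)oxy]-15-(furan-3-yl)-4,8,12-trimethylpentadeca-7,11-dienoate | COC(=O)[C@@H](C[C@H](C)CC/C=C(\C)CC/C=C(\C)CCCc1ccoc1)O[Si](C)(C)C(C)(C)C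
F5 | step 6 | (2E)-5-(3,3-dimethyloxiran-2-yl)-3-methylpent-2-en-1-yl benzoate (racemic) | O=C(OC/C=C(\C)CCC1OC1(C)C)c1ccccc1
F6 | step 6 | (2E)-3,7-dimethyl-6-[(trimethylsilyl)oxy]octa-2,7-dien-1-yl benzoate (racemic) | O=C(OC/C=C(\C)CCC(O[Si](C)(C)C)C(C)=C)c1ccccc1
F7 | step 6 | (2E)-6-hydroxy-3,7-dimethylocta-2,7-dien-1-yl benzoate (racemic) | O=C(OC/C=C(\C)CCC(O)C(C)=C)c1ccccc1
F8 | step 8 | 2-[(2E,6E)-8-(benzoyloxy)-2,6-dimethylocta-2,6-dien-1-yl]-3-(furan-3-yl)propanoic acid (racemic) | O=C(OC/C=C(\C)CC/C=C(\C)CC(Cc1ccoc1)C(O)=O)c1ccccc1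
F9 | step 8 | 2-thioxopyridin-1(2H)-yl 2-[(2E,6E)-8-(benzoyloxy)-2,6-dimethylocta-2,6-dien-1-yl]-3-(furan-3-yl)propanoate (racemic) | O=C(OC/C=C(\C)CC/C=C(\C)CC(Cc1ccoc1)C(=O)On1ccccc1=S)c1ccccc1
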